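The numbers of this flask are invented.

The ratio to watch is partner charged to substrate charged, 1.00, which looks like enough until you count the protic impurity, which takes partner one for one.

| flask | substrate | partner | protic impurity | time | remark |
|---|---|---|---|---|---|
| eta | 0.050 M (in portions, 3, over 8.0 h) | 0.0500 M | 0.0250 M | 12 h | first portion at the start, last at 8.0 h |
| theta | 0.050 M | 0.0500 M (fed, over 8.0 h) | 0.0250 M | 12 h | all else is in the flask from the start; the feed brings no volume worth counting |
| alpha | 0.050 M (fed, over 8.0 h) | 0.0500 M | 0.0250 M | 12 h | all else is in the flask from the start; the feed brings no volume worth counting |
| beta | 0.050 M | 0.0500 M | 0.0250 M | 12 h | everything together at the start |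

    substrate + partner → target, rate k1*[substrate]^0.5*[partner]^0.5 (k1 = 0.0068 min⁻¹)
    target → over-reaction product (k2 = 6.2 × 10⁻⁴ min⁻¹)
    partner + protic impurity → quenched reagent (k3 = 0.42 L mol⁻¹ min⁻¹)

1. the flask that comes out highest in amount of target, in percent of the substrate charged, or "all alike" when all lie within 1.5 percentage points (eta / theta / alpha / beta / all alike)
2. target at the end, in percent of the substrate charged, eta
3. target at the end, in percent of the substrate charged, theta
4. target at the end, in percent of the substrate charged, alpha
5. target at the end, in percent of the substrate charged, beta

You are taking over these flasks, so here is my note. Count what is left, not what is made. Once partner is gone, the fraction of substrate converted is the free partner share, (c(partner) − c(protic impurity))/c(substrate) at the charges, 50.0%, plus the charge ratio of protic impurity to substrate, 0.500, multiplied by the fraction of protic impurity still left.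

How much impurity survives follows the rate of the wanted step over the rate of the quench, 0.648 at the charges of beta. With c(substrate) and c(protic impurity) held, that ratio goes as one over the square root of c(partner). In eta the first portion meets the whole partner charge, so the ratio starts at 0.374, lower than in beta. I expect alpha to start no better, its substrate arriving by the feed, and theta, with partner trickling into the full substrate charge, to stay above 0.648. So I put theta first, with eta and alpha last.

Target made at the start and held for 12 h keeps 64.0% of itself, so the free partner share made that early gives 32.0%, my rough low mark for each flask. Do not quicken the partner feed in theta, since a higher c(partner), the rest held, lowers the ratio.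

The forecast names theta, with eta 37%, theta 54%, alpha 39% and beta 42%, reasoning that “keeping partner scarce by feeding it slowly favours the product”.

The simulation gives eta 38.5%, theta 56.0%, alpha 38.5% and beta 42.1%, so theta comes out highest.

In theta the limiting reagent, partner, ends at 0% with 46.9% of the protic impurity left, so the count gives 73.4% converted, and 27% of the substrate remains. The neighbouring flask is eta with c(substrate) at 0.030 M, which lifts the free partner share to 83.3%. This flask still holds 0.273% of its partner beside 2.47% of its impurity, so the count, with that partner taken off, gives 84.9% converted. That neighbour ends with 15.1% of its substrate left and 64.9% target.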